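## Retrosynthetic overview

1. 8 ⇒ 7: the last step removes two benzyl ethers, the only protecting groups in the route.
2. 7 ⇒ 4 + 5: the C8–C8'' bond is cut between two intact flavones. Both carbons are innately nucleophilic enol-type carbons of phloroglucinol rings. One half is therefore polarity-reversed into a flavon-8-yl cation (enolonium-type) equivalent, the aryllead triacetate 4. The other half keeps its natural polarity as the 7-phenoxide 5, and a chiral amine on lead sets the axis in the same event.
3. 4 ⇒ 2 ⇒ 1: C8–H plumbation of the dibenzyl ether of acacetin.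
4. Ring order: no ring is built. Rings A, B and C of both halves arrive intact in acacetin 1, which supplies both halves.

Assumption: the SMILES carries no descriptor for the stereogenic 8,8'' axis (SMILES cannot express it), so the single enantiomer is taken as (aR). The axis is given in the names, and brucine is assumed to induce the (aR) sense, to be confirmed by exciton-coupled CD of 7.

Assumption: acacetin is bought as a multigram catalogue compound.

## Route

Step 1
Reactants: 1 acacetin (5,7-dihydroxy-4'-methoxyflavone)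
Product: 2 5,7-bis(benzyloxy)-4'-methoxyflavone (5,7-di-O-benzylacacetin)
Conditions: BnBr (3 equiv), K2CO3 (4 equiv), DMF, 80 °C, 12 h
Reagents that add atoms: benzyl bromide, BrCc1ccccc1
Why: Twofold Williamson ether synthesis, in which the acidic 7-OH reacts first and excess base in hot DMF overcomes the 5-OH to C4=O hydrogen bond, so both phenols are masked against oxidation by tetravalent lead, ring A stays electron-rich, and benzyl (unlike methyl) can later be removed without touching the 4'-OMe group.

Step 2
Reactants: 2 5,7-bis(benzyloxy)-4'-methoxyflavone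
Product: 4 [5,7-bis(benzyloxy)-4'-methoxyflavon-8-yl]lead triacetate, via flavon-8-ylmercury acetate 3 (not isolated)
Conditions: Pb(OAc)4 (1.1 equiv), Hg(OAc)2 (10 mol%), CHCl3, 40 °C, dark, 16 h; water wash, precipitate from CHCl3–hexane
Reagents that add atoms: lead tetraacetate, CC(=O)O[Pb](OC(C)=O)(OC(C)=O)OC(C)=O
Why: Electrophilic aromatic plumbation (the direct plumbylation known for 1,3-di- and 1,3,5-trimethoxybenzene), relayed by catalytic mercuration to 3 and Hg-to-Pb exchange as in Pinhey aryllead syntheses, should go to C8 because that carbon is ortho/para to three oxygen donors, is where 5,7-dialkoxyflavones are halogenated and is less crowded than C6 between two benzyloxy groups, so this innately nucleophilic carbon becomes an isolable flavon-8-yl cation equivalent.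

Step 3
Reactants: 4 [5,7-bis(benzyloxy)-4'-methoxyflavon-8-yl]lead triacetate; 1 acacetin
Product: 7 (aR)-5,7-bis(benzyloxy)-5'',7''-dihydroxy-4',4'''-dimethoxy-8,8''-biflavone, via lithium acacetin-7-olate 5 (not isolated), via flavonyl(flavonyloxy)lead diacetate 6 (not isolated)
Conditions: 1, LiN(SiMe3)2 (1.0 equiv), THF, 0 °C, evaporate; brucine (3 equiv), 4 Å MS, PhMe–CH2Cl2 2:1, −20 °C; add 4 (1.1 equiv), −20 °C to rt, 24 h; 1 M HCl wash (recovers brucine), SiO2, recrystallise to >99% ee
Reagents that add atoms: none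
Why: Proposed new method: this is a Pinhey arylation (ligand coupling on tetravalent lead) run atroposelectively with a chiral amine ligand, the closest known reaction type being the brucine-mediated asymmetric coupling of lithium phenoxides with ortho-substituted aryllead triacetates, here extended to two flavone partners; phenoxide 5 displaces one acetate of 4 to give 6, the polarity-reversed C8 is then transferred to the ortho carbon C8'' of the O-bound phenoxide with expulsion of Pb(OAc)2, C8'' is preferred over C6'' because only the 7''-OH is ionised and the chelated 5''-OH preserves the 7-hydroxychromone bond fixation that also directs Mannich and Claisen reactions of 5,7-dihydroxyflavones to C8, and brucine bound to lead makes the two helical approaches of the flavonyl group diastereomeric, so the 8,8'' axis is set as (aR) in the bond-forming event and is then locked by its four ortho oxygen substituents.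

Step 4
Reactants: 7 (aR)-5,7-bis(benzyloxy)-5'',7''-dihydroxy-4',4'''-dimethoxy-8,8''-biflavone
Product: 8 target
Conditions: H2 (1 atm), Pd/C (10 wt%), THF–MeOH 1:1, rt, 6 h
Reagents that add atoms: none
Why: Catalytic hydrogenolysis of the two aryl benzyl ethers is faster at room temperature than reduction of the conjugated C2=C3 bond, leaves the 4'- and 4'''-methyl ethers untouched and is far too mild to rotate the tetra-ortho-substituted axis.

## Compound list

1 | acacetin, 5,7-dihydroxy-2-(4-methoxyphenyl)-4H-chromen-4-one | COc1ccc(-c2cc(=O)c3c(O)cc(O)cc3o2)cc1 | starting material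
2 | 5,7-bis(benzyloxy)-2-(4-methoxyphenyl)-4H-chromen-4-one | COc1ccc(-c2cc(=O)c3c(OCc4ccccc4)cc(OCc4ccccc4)cc3o2)cc1 | intermediate
3 | [5,7-bis(benzyloxy)-2-(4-methoxyphenyl)-4-oxo-4H-chromen-8-yl]mercury acetate (not isolated) | COc1ccc(-c2cc(=O)c3c(OCc4ccccc4)cc(OCc4ccccc4)c([Hg]OC(C)=O)c3o2)cc1 | intermediate
4 | [5,7-bis(benzyloxy)-2-(4-methoxyphenyl)-4-oxo-4H-chromen-8-yl]lead triacetate | COc1ccc(-c2cc(=O)c3c(OCc4ccccc4)cc(OCc4ccccc4)c([Pb](OC(C)=O)(OC(C)=O)OC(C)=O)c3o2)cc1 | intermediate
5 | lithium 5-hydroxy-2-(4-methoxyphenyl)-4-oxo-4H-chromen-7-olate (not isolated) | [Li+].COc1ccc(-c2cc(=O)c3c(O)cc([O-])cc3o2)cc1 | intermediate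
6 | diacetoxy[5,7-bis(benzyloxy)-4'-methoxyflavon-8-yl][5-hydroxy-4'-methoxyflavon-7-yloxy]plumbane (not isolated) | COc1ccc(-c2cc(=O)c3c(OCc4ccccc4)cc(OCc4ccccc4)c([Pb](OC(C)=O)(OC(C)=O)Oc4cc(O)c5c(=O)cc(-c6ccc(OC)cc6)oc5c4)c3o2)cc1 | intermediate
7 | (aR)-5,7-bis(benzyloxy)-5'',7''-dihydroxy-4',4'''-dimethoxy-8,8''-biflavone | COc1ccc(-c2cc(=O)c3c(OCc4ccccc4)cc(OCc4ccccc4)c(-c4c(O)cc(O)c5c(=O)cc(-c6ccc(OC)cc6)oc45)c3o2)cc1 | intermediate
8 | (aR)-5,5'',7,7''-tetrahydroxy-4',4'''-dimethoxy-8,8''-biflavone | COc1ccc(-c2cc(=O)c3c(O)cc(O)c(-c4c(O)cc(O)c5c(=O)cc(-c6ccc(OC)cc6)oc45)c3o2)cc1 | target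

## Step count and risks

Total step count: 4. Longest linear sequence: 4 (1 → 2 → 4 → 7 → 8; compound 1 enters a second time in step 3).

**Most likely to fail, first: step 3.**
- The 7-phenoxide is a vinylogous carboxylate and may couple sluggishly.
- Some C6'' arylation may occur.
- The lithium salt is poorly soluble.
- Neither the level nor the sense of induction by brucine is secured for these partners.

The fallback sets out from 4 and 1 and comes back at 7. It replaces reagent control by resolution.
- The same lead arylation is run without chiral amine (pyridine 3 equiv, CHCl3, 40 °C). This gives racemic 5,7-bis(benzyloxy)-5'',7''-dihydroxy-4',4'''-dimethoxy-8,8''-biflavone F3.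
- Its only unchelated phenol, the 7''-OH, is acylated with (1S)-camphanic chloride (Et3N, DMAP, CH2Cl2, 0 °C).
- The (aR)-7''-O-[(1S)-camphanoyl] ester F4 is separated from the (aS)-7''-O-[(1S)-camphanoyl] ester F5 by chromatography and crystallisation. This also removes any 6''-linked regioisomer, and the axes are assigned by CD.
- Methanolysis of F4 (K2CO3, MeOH–THF, 0 °C) returns to 7. Either antipode is reachable this way.

**Second: step 2.**
- Ring A carries the C4 carbonyl and is less reactive than trimethoxybenzene, so plumbation may stall.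
- It may also be undone by protodeplumbation.

The fallback sets out from 2 and comes back at 4. It replaces C–H metalation by halogenation and metal exchange.
- NIS with catalytic CF3CO2H in MeCN at rt gives 8-iodo-5,7-bis(benzyloxy)-4'-methoxyflavone F1.
- Stannylation with (Bu3Sn)2 and Pd(PPh3)4 (5 mol%) in PhMe at 110 °C gives 5,7-bis(benzyloxy)-4'-methoxy-8-(tributylstannyl)flavone F2.
- Tin-to-lead exchange (Pb(OAc)4, Hg(OAc)2 10 mol%, CHCl3, 40 °C) delivers 4.

**Third: step 4.**
- Traces of lead carried over from step 3 can poison Pd/C.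
- Prolonged exposure can reduce C2=C3.
- Compound 8 is poorly soluble.

The fallback sets out from 7 and comes back at 8. It replaces reductive hydrogenolysis by non-reductive Lewis-acid ether cleavage with a cation trap: BCl3 (6 equiv), pentamethylbenzene (6 equiv), CH2Cl2, −78 °C, then MeOH quench. Aryl methyl ethers survive at this temperature. This fallback makes no new compound (F0).

## Further compounds

F1 | step 2 | 8-iodo-5,7-bis(benzyloxy)-2-(4-methoxyphenyl)-4H-chromen-4-one | COc1ccc(-c2cc(=O)c3c(OCc4ccccc4)cc(OCc4ccccc4)c(I)c3o2)cc1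
F2 | step 2 | 5,7-bis(benzyloxy)-2-(4-methoxyphenyl)-8-(tributylstannyl)-4H-chromen-4-one | COc1ccc(-c2cc(=O)c3c(OCc4ccccc4)cc(OCc4ccccc4)c([Sn](CCCC)(CCCC)CCCC)c3o2)cc1
F3 | step 3 | racemic 5,7-bis(benzyloxy)-5'',7''-dihydroxy-4',4'''-dimethoxy-8,8''-biflavone | COc1ccc(-c2cc(=O)c3c(OCc4ccccc4)cc(OCc4ccccc4)c(-c4c(O)cc(O)c5c(=O)cc(-c6ccc(OC)cc6)oc45)c3o2)cc1
F4 | step 3 | (aR)-5,7-bis(benzyloxy)-5''-hydroxy-4',4'''-dimethoxy-8,8''-biflavon-7''-yl (1S,4R)-camphanate | COc1ccc(-c2cc(=O)c3c(OCc4ccccc4)cc(OCc4ccccc4)c(-c4c(OC(=O)[C@@]67CC[C@@](C)(C(=O)O6)C7(C)C)cc(O)c5c(=O)cc(-c6ccc(OC)cc6)oc45)c3o2)cc1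
F5 | step 3 | (aS)-5,7-bis(benzyloxy)-5''-hydroxy-4',4'''-dimethoxy-8,8''-biflavon-7''-yl (1S,4R)-camphanate | COc1ccc(-c2cc(=O)c3c(OCc4ccccc4)cc(OCc4ccccc4)c(-c4c(OC(=O)[C@@]67CC[C@@](C)(C(=O)O6)C7(C)C)cc(O)c5c(=O)cc(-c6ccc(OC)cc6)oc45)c3o2)cc1
F0 | step 4 | none | none
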